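**Plan**
- Locants (elemane): carbocycle C5–C10 (C5 carries isopropenyl C4(=C3)C15; C10 carries methyl and vinyl C1=C2); γ-lactone ring O–C6–C7–C11–C12; acyloxy on C8. Retrosynthetic cuts, in order: the C8 ester; C5–H (allylic transposition from a C3 chloride); the lactone O–C6 bond; C5–C4 (Stille); C7–C11 (Michael); the two C10 substituents.
- Forward: the carbocycle is present from the start (cyclohexa-1,3-diene). It is oxygenated at C8, quaternized at C10, joined at C7 to a lactic acid unit held in a temporary dioxolanone ring, and joined at C5 to the isopropenyl carbons. The γ-lactone is the only ring made and is closed last, by O–C6 bond formation.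
- Enabling feature: the lactone oxygen sits on C6, next to C5, which carries the isopropenyl group. With C5 kept sp2, the precursor holds a conjugated diene C6=C5–C4=C3 whose terminus C6 is adjacent to C7, the carbon that carries the C11–C12 acid. A palladium-catalysed 1,4-oxidation can therefore close the five-membered ring at C6 and leave an allyl unit C5–C4–C3, from which C5–H and the isopropenyl group are then set.
- Stereochemistry: C8 from an enantioselective Kornblum–DeLaMare desymmetrization; C10 and C7 by attack anti to the C8 silyloxy group; C11 from (R)-lactic acid through its pivalaldehyde acetal; C6 by the tether (cis fusion); C5 by hydride delivery anti to the axial O6/vinyl pair.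

Key step: step 12

Remark: in step 2 the quasi-enantiomeric form of the cinchona base that gives the (R)-enone is assumed to be chosen. The carbinol configuration of 8 and the geometry of the C4=C5 bond of 19 are inconsequential (19 is drawn as the expected Z isomer). TBS = tert-butyldimethylsilyl.

Step 1
Reactants: 1 cyclohexa-1,3-diene
Product: 2 meso-2,3-dioxabicyclo[2.2.2]oct-5-ene
Conditions: O2, tetraphenylporphyrin (cat.), visible light, CH2Cl2, 0 °C
Reagents that add atoms: dioxygen, O=O
Why: Photosensitized [4+2] cycloaddition of singlet oxygen to the s-cis diene should give the bicyclic endoperoxide, whose bridgehead carbons are necessarily cis and enantiotopic, so no stereocontrol is needed.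

Step 2
Reactants: 2 meso-2,3-dioxabicyclo[2.2.2]oct-5-ene
Product: 3 (R)-4-hydroxycyclohex-2-en-1-one
Conditions: 9-O-acyl-6'-hydroxy cinchona alkaloid base (10 mol %), CH2Cl2, 23 °C
Reagents that add atoms: none
Why: Kornblum–DeLaMare rearrangement: the chiral base should remove one of the two enantiotopic bridgehead hydrogens with O–O cleavage, so that this carbon becomes the ketone and the other bridgehead becomes the C8 carbinol stereocentre, with the configuration fixed by the catalyst.

Step 3
Reactants: 3 (R)-4-hydroxycyclohex-2-en-1-one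
Product: 4 (R)-4-(TBS-oxy)cyclohex-2-en-1-one
Conditions: TBSCl, imidazole, DMF, 23 °C
Reagents that add atoms: tert-butyldimethylsilyl chloride, CC(C)(C)[Si](C)(C)Cl
Why: Imidazole-promoted silylation of the secondary allylic alcohol leaves C8 untouched and blocks the oxygen for the enolate chemistry that follows.

Step 4
Reactants: 4 (R)-4-(TBS-oxy)cyclohex-2-en-1-one
Product: 6 (4R,6R)-4-(TBS-oxy)-6-methylcyclohex-2-en-1-one, via kinetic lithium enolate 5 (not isolated)
Conditions: LiN(iPr)2, THF, −78 °C; MeI, −78 → −40 °C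
Reagents that add atoms: iodomethane, CI
Why: Kinetic α'-deprotonation gives the cross-conjugated enolate, which is methylated at C10 in an SN2 enolate alkylation; the C10 configuration formed here does not matter because C10 is planarized again in step 5.

Step 5
Reactants: 6 (4R,6R)-4-(TBS-oxy)-6-methylcyclohex-2-en-1-one
Product: 8 (4R,6S)-4-(TBS-oxy)-6-(1-hydroxyethyl)-6-methylcyclohex-2-en-1-one, via tetrasubstituted lithium enolate 7 (not isolated)
Conditions: LiN(iPr)2, THF, −78 °C; MeCHO, −78 °C; AcOH, −78 °C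
Reagents that add atoms: acetaldehyde, CC=O
Why: Aldol addition of the fully substituted kinetic enolate to acetaldehyde should create quaternary C10 with the new two-carbon branch anti to the pseudoaxial C8 silyloxy group (1,3-shielding of the syn face), leaving the methyl group cis to O8; the cold acidic quench is meant to prevent retro-aldol.

Step 6
Reactants: 8 (4R,6S)-4-(TBS-oxy)-6-(1-hydroxyethyl)-6-methylcyclohex-2-en-1-one
Product: 9 (4R,6S)-4-(TBS-oxy)-6-ethenyl-6-methylcyclohex-2-en-1-one
Conditions: methyl N-(triethylammoniosulfonyl)carbamate, toluene, 70 °C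
Reagents that add atoms: none
Why: Burgess dehydration (syn elimination through the sulfamate ester) can only take a hydrogen from the terminal methyl group because C10 is quaternary, so the vinyl group should form regiospecifically without touching C8 or C10.

Step 7
Reactants: 10 (R)-lactic acid
Product: 11 (2R,5R)-2-tert-butyl-5-methyl-1,3-dioxolan-4-one
Conditions: pivalaldehyde, TsOH (cat.), pentane, reflux with water separator; crystallization
Reagents that add atoms: pivalaldehyde, CC(C)(C)C=O
Why: Acid-catalysed acetalization with azeotropic removal of water gives the 2,5-cis dioxolanone as the thermodynamic, crystalline diastereomer, in which the new acetal stereocentre stores the chirality of lactic acid (self-regeneration of stereocentres).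

Step 8
Reactants: 11 (2R,5R)-2-tert-butyl-5-methyl-1,3-dioxolan-4-one; 9 (4R,6S)-4-(TBS-oxy)-6-ethenyl-6-methylcyclohex-2-en-1-one
Product: 14 (3R,4R,6S)-4-(TBS-oxy)-3-[(2R,4S)-2-tert-butyl-4-methyl-5-oxo-1,3-dioxolan-4-yl]-6-ethenyl-6-methylcyclohex-1-en-1-yl triflate, via dioxolanone lithium enolate 12 (not isolated), via Michael adduct lithium enolate 13 (not isolated)
Conditions: 11, LiN(iPr)2, THF, −78 °C; 9, DMPU, −78 → −40 °C; PhNTf2, −78 → 0 °C
Reagents that add atoms: N-phenylbis(trifluoromethanesulfonimide), O=S(=O)(N(c1ccccc1)S(=O)(=O)C(F)(F)F)C(F)(F)F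
Why: Michael addition followed by O-triflation of the resulting enolate: the nucleophile should attack C7 anti to the adjacent C8 silyloxy group and through its face anti to the tert-butyl group, which sets C7 and C11 (retention with respect to lactic acid); 1,2-addition is disfavoured by the neopentyl-type carbonyl next to quaternary C10, and only the C5=C6 enolate can exist, so triflation is regiospecific.

Step 9
Reactants: 14 enol triflate
Product: 15 (2R,5S)-2-tert-butyl-5-[(1R,4S,6R)-6-(TBS-oxy)-4-ethenyl-4-methyl-3-(prop-1-en-2-yl)cyclohex-2-en-1-yl]-5-methyl-1,3-dioxolan-4-one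
Conditions: tributyl(prop-1-en-2-yl)stannane, Pd(PPh3)4 (5 mol %), LiCl, THF, 65 °C
Reagents that add atoms: tributyl(prop-1-en-2-yl)stannane, CCCC[Sn](CCCC)(CCCC)C(C)=C
Why: Stille coupling of the enol triflate (LiCl-promoted) should put the isopropenyl carbons C4, C3 and C15 on C5 under neutral conditions that spare the base-labile dioxolanone and create no stereocentre.

Step 10
Reactants: 15 diene dioxolanone
Product: 16 (2S)-2-[(1R,4S,6R)-6-(TBS-oxy)-4-ethenyl-4-methyl-3-(prop-1-en-2-yl)cyclohex-2-en-1-yl]-2-hydroxypropanoic acid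
Conditions: LiOH, THF–H2O, 23 °C; then 1 M HCl to pH 3
Reagents that add atoms: lithium hydroxide, [Li+].[OH-]
Why: Saponification: hydroxide adds to the acylal-type carbonyl C12 and the hemiacetal so released collapses to pivalaldehyde, unmasking the acid and the tertiary C11 hydroxyl; C11 carries no hydrogen and cannot epimerize.

Step 11
Reactants: 16 hydroxy acid
Product: 18 (2S)-2-acetoxy-2-[(1R,4S,6R)-6-(TBS-oxy)-4-ethenyl-4-methyl-3-(prop-1-en-2-yl)cyclohex-2-en-1-yl]propanoic acid, via mixed acetic anhydride 17 (not isolated)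
Conditions: Ac2O, Et3N, DMAP (0.2 equiv), CH2Cl2, 0 → 23 °C; then H2O–THF, 23 °C
Reagents that add atoms: acetic anhydride, CC(=O)OC(C)=O
Why: DMAP-catalysed acetylation of the tertiary alcohol; the carboxyl group is acetylated in passing to the mixed anhydride, which the aqueous stir should hydrolyse at its unhindered acetyl carbonyl to return the free acid.

Step 12
Reactants: 18 acetoxy diene acid
Product: 19 (3S,3aR,4R,6S,7Z,7aS)-3-acetoxy-4-(TBS-oxy)-7-(1-chloropropan-2-ylidene)-6-ethenyl-3,6-dimethylhexahydro-1-benzofuran-2(3H)-one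
Conditions: Pd(OAc)2 (5 mol %), LiCl (4 equiv), p-benzoquinone (2 equiv, added in portions), acetone–AcOH 4:1, 23 °C
Reagents that add atoms: lithium chloride, [Li+].[Cl-]
Why: Palladium-catalysed intramolecular 1,4-oxidation of a conjugated diene (1,4-chlorolactonization): divalent palladium binds the diene C6=C5–C4=C3 on the face away from the C7 side chain, the C12 carboxylate attacks the terminus C6 anti to the metal and leaves an η3-allylpalladium unit over C5–C4–C3, chloride then attacks the unhindered terminus C3, and the zerovalent palladium released is reoxidized by benzoquinone. The closest known reaction type is the palladium-catalysed 1,4-acyloxychlorination and lactonization of dienylacetic acids. The γ-lactone closes in the 5-exo-trig mode at C6, the only position from which the allyl system can form. The new stereocentre C6 is controlled by C7, because the five-membered ring can only close on the face that carries the tether, which gives the cis ring fusion. The step needs attack at C6 instead of C5 or C3 and reaction of the diene in preference to the isolated vinyl group; the short tether (5-ring at C6 against 6-ring at C5 or 8-ring at C3) and the allyl stabilization open only to the diene should secure both, while the tertiary acetate and the silyl ether are inert. The geometry of the new C4=C5 bond is of no consequence because step 13 passes through the allyl system again.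

Step 13
Reactants: 19 allylic chloride lactone
Product: 20 (3S,3aR,4R,6S,7R,7aR)-3-acetoxy-4-(TBS-oxy)-6-ethenyl-3,6-dimethyl-7-(prop-1-en-2-yl)hexahydro-1-benzofuran-2(3H)-one
Conditions: Pd2(dba)3 (2.5 mol %), PBu3 (10 mol %), HCO2H, Et3N, THF, 50 °C
Reagents that add atoms: none
Why: Palladium-catalysed formate reduction with allylic transposition: zerovalent palladium ionizes the primary allylic chloride far faster than the allylic lactone C6–O bond, and the palladium hydride formed by decarboxylation of formate delivers hydrogen to the more substituted allyl terminus C5 (the usual outcome with PBu3) from the top face, because in the favoured chair the lactone oxygen on C6 and the vinyl group on C10 are both axial on the bottom face; this sets C5 and forms the isopropenyl group.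

Step 14
Reactants: 20 silyl ether lactone
Product: 21 (3S,3aS,4R,6S,7R,7aR)-3-acetoxy-6-ethenyl-4-hydroxy-3,6-dimethyl-7-(prop-1-en-2-yl)hexahydro-1-benzofuran-2(3H)-one
Conditions: HF·pyridine, pyridine, THF, 0 → 23 °C
Reagents that add atoms: none
Why: Acidic fluoride desilylation frees the C8 hydroxyl; the buffered acidic medium avoids base-induced acetyl migration from O11 to O8 and opening of the lactone, and no stereocentre is affected.

Step 15
Reactants: 21 hydroxy lactone; 22 3-methylbut-3-enoic acid
Product: 23 (3S,3aS,4R,6S,7R,7aR)-3-acetoxy-6-ethenyl-3,6-dimethyl-2-oxo-7-(prop-1-en-2-yl)octahydro-1-benzofuran-4-yl 3-methylbut-3-enoate (target)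
Conditions: DCC, DMAP (0.1 equiv), CH2Cl2, −20 → 0 °C
Reagents that add atoms: none
Why: Steglich esterification acylates O8 with retention at C8 (acyl–oxygen bond formation); the low temperature and small amount of DMAP are meant to suppress migration of the β,γ-double bond of the acyl group into conjugation.

**Compound list**
1 | cyclohexa-1,3-diene | C1=CC=CCC1 | starting material
2 | meso-2,3-dioxabicyclo[2.2.2]oct-5-ene (cis-bridged endoperoxide) | C1C[C@@H]2C=C[C@H]1OO2 | intermediate
3 | (R)-4-hydroxycyclohex-2-en-1-one | C1C[C@@H](O)C=CC1=O | intermediate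
4 | (R)-4-[(tert-butyldimethylsilyl)oxy]cyclohex-2-en-1-one | C1C[C@@H](O[Si](C)(C)C(C)(C)C)C=CC1=O | intermediate
5 | lithium (4R)-4-[(tert-butyldimethylsilyl)oxy]cyclohexa-1,5-dien-1-olate (formed in the flask) | [Li+].[O-]C1=CC[C@@H](O[Si](C)(C)C(C)(C)C)C=C1 | intermediate
6 | (4R,6R)-4-[(tert-butyldimethylsilyl)oxy]-6-methylcyclohex-2-en-1-one (trans; the C6 epimer serves equally) | C[C@@H]1C[C@@H](O[Si](C)(C)C(C)(C)C)C=CC1=O | intermediate
7 | lithium (4R)-4-[(tert-butyldimethylsilyl)oxy]-2-methylcyclohexa-1,5-dien-1-olate (formed in the flask) | [Li+].[O-]C1=C(C)C[C@@H](O[Si](C)(C)C(C)(C)C)C=C1 | intermediate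
8 | (4R,6S)-4-[(tert-butyldimethylsilyl)oxy]-6-(1-hydroxyethyl)-6-methylcyclohex-2-en-1-one (carbinol epimers) | CC(O)[C@]1(C)C[C@@H](O[Si](C)(C)C(C)(C)C)C=CC1=O | intermediate
9 | (4R,6S)-4-[(tert-butyldimethylsilyl)oxy]-6-ethenyl-6-methylcyclohex-2-en-1-one | C=C[C@]1(C)C[C@@H](O[Si](C)(C)C(C)(C)C)C=CC1=O | intermediate
10 | (R)-lactic acid | C[C@@H](O)C(=O)O | starting material
11 | (2R,5R)-2-tert-butyl-5-methyl-1,3-dioxolan-4-one (cis) | C[C@H]1O[C@@H](C(C)(C)C)OC1=O | intermediate
12 | lithium (2R)-2-tert-butyl-5-methyl-1,3-dioxol-4-olate (formed in the flask) | [Li+].[O-]C1=C(C)O[C@@H](C(C)(C)C)O1 | intermediate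
13 | lithium (3R,4R,6S)-4-[(tert-butyldimethylsilyl)oxy]-3-[(2R,4S)-2-tert-butyl-4-methyl-5-oxo-1,3-dioxolan-4-yl]-6-ethenyl-6-methylcyclohex-1-en-1-olate (formed in the flask) | C=C[C@]1(C)C[C@@H](O[Si](C)(C)C(C)(C)C)[C@H]([C@]2(C)O[C@@H](C(C)(C)C)OC2=O)C=C1[O-].[Li+] | intermediate
14 | (3R,4R,6S)-4-[(tert-butyldimethylsilyl)oxy]-3-[(2R,4S)-2-tert-butyl-4-methyl-5-oxo-1,3-dioxolan-4-yl]-6-ethenyl-6-methylcyclohex-1-en-1-yl trifluoromethanesulfonate | C=C[C@]1(C)C[C@@H](O[Si](C)(C)C(C)(C)C)[C@H]([C@]2(C)O[C@@H](C(C)(C)C)OC2=O)C=C1OS(=O)(=O)C(F)(F)F | intermediate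
15 | (2R,5S)-2-tert-butyl-5-[(1R,4S,6R)-6-[(tert-butyldimethylsilyl)oxy]-4-ethenyl-4-methyl-3-(prop-1-en-2-yl)cyclohex-2-en-1-yl]-5-methyl-1,3-dioxolan-4-one | C=C[C@]1(C)C[C@@H](O[Si](C)(C)C(C)(C)C)[C@H]([C@]2(C)O[C@@H](C(C)(C)C)OC2=O)C=C1C(C)=C | intermediate
16 | (2S)-2-[(1R,4S,6R)-6-[(tert-butyldimethylsilyl)oxy]-4-ethenyl-4-methyl-3-(prop-1-en-2-yl)cyclohex-2-en-1-yl]-2-hydroxypropanoic acid | C=C[C@]1(C)C[C@@H](O[Si](C)(C)C(C)(C)C)[C@H]([C@](C)(O)C(=O)O)C=C1C(C)=C | intermediate
17 | acetic (2S)-2-acetoxy-2-[(1R,4S,6R)-6-[(tert-butyldimethylsilyl)oxy]-4-ethenyl-4-methyl-3-(prop-1-en-2-yl)cyclohex-2-en-1-yl]propanoic anhydride (formed in the flask) | C=C[C@]1(C)C[C@@H](O[Si](C)(C)C(C)(C)C)[C@H]([C@](C)(OC(C)=O)C(=O)OC(C)=O)C=C1C(C)=C | intermediate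
18 | (2S)-2-acetoxy-2-[(1R,4S,6R)-6-[(tert-butyldimethylsilyl)oxy]-4-ethenyl-4-methyl-3-(prop-1-en-2-yl)cyclohex-2-en-1-yl]propanoic acid | C=C[C@]1(C)C[C@@H](O[Si](C)(C)C(C)(C)C)[C@H]([C@](C)(OC(C)=O)C(=O)O)C=C1C(C)=C | intermediate
19 | (3S,3aR,4R,6S,7Z,7aS)-3-acetoxy-4-[(tert-butyldimethylsilyl)oxy]-7-(1-chloropropan-2-ylidene)-6-ethenyl-3,6-dimethylhexahydro-1-benzofuran-2(3H)-one | C=C[C@]1(C)C[C@@H](O[Si](C)(C)C(C)(C)C)[C@H]2[C@H](OC(=O)[C@@]2(C)OC(C)=O)/C1=C(/C)CCl | intermediate
20 | (3S,3aR,4R,6S,7R,7aR)-3-acetoxy-4-[(tert-butyldimethylsilyl)oxy]-6-ethenyl-3,6-dimethyl-7-(prop-1-en-2-yl)hexahydro-1-benzofuran-2(3H)-one | C=C[C@]1(C)C[C@@H](O[Si](C)(C)C(C)(C)C)[C@H]2[C@H](OC(=O)[C@@]2(C)OC(C)=O)[C@@H]1C(=C)C | intermediate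
21 | (3S,3aS,4R,6S,7R,7aR)-3-acetoxy-6-ethenyl-4-hydroxy-3,6-dimethyl-7-(prop-1-en-2-yl)hexahydro-1-benzofuran-2(3H)-one | C=C[C@]1(C)C[C@@H](O)[C@H]2[C@H](OC(=O)[C@@]2(C)OC(C)=O)[C@@H]1C(=C)C | intermediate
22 | 3-methylbut-3-enoic acid | C=C(C)CC(=O)O | starting material
23 | (3S,3aS,4R,6S,7R,7aR)-3-acetoxy-6-ethenyl-3,6-dimethyl-2-oxo-7-(prop-1-en-2-yl)octahydro-1-benzofuran-4-yl 3-methylbut-3-enoate | C=C[C@]1(C)C[C@@H](OC(=O)CC(=C)C)[C@H]2[C@H](OC(=O)[C@@]2(C)OC(C)=O)[C@@H]1C(=C)C | target

**Step count**
Total: 15 steps. Longest linear sequence: 14 steps (steps 1–6 and 8–15; step 7 is the side branch).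

**Steps most likely to fail**

Step 8. The fully substituted dioxolanone enolate is thermally labile and may decompose, or merely transfer a proton, before it adds to the hindered β-carbon C7. The fallback makes the C7–C11 bond with a radical and sets out from 11. N-Bromosuccinimide with AIBN in refluxing CCl4 should give (2S,5S)-5-bromo-2-tert-butyl-5-methyl-1,3-dioxolan-4-one F1 (either C5 epimer serves). Slow addition of (Me3Si)3SiH and AIBN to F1 and enone 9 in benzene at 80 °C should effect a Giese addition of the dioxolanonyl radical to C7, anti to the silyloxy group and anti to the tert-butyl group. This gives (2R,5S)-2-tert-butyl-5-[(1R,2R,4S)-2-[(tert-butyldimethylsilyl)oxy]-4-ethenyl-4-methyl-5-oxocyclohexyl]-5-methyl-1,3-dioxolan-4-one F2. KN(SiMe3)2 then PhNTf2 in THF at −78 °C converts F2 into triflate 14 (only the C5=C6 enolate can form), where the route is rejoined.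

Step 12. Benzoquinone may consume the diene by Diels–Alder addition, divalent palladium may fail to engage the twisted, hindered diene, or the carboxylate may add at C5. The fallback is a metal-free electrophilic 1,4-iodolactonization and sets out from 18. N-Iodosuccinimide with NaHCO3 in MeCN at 0 °C should attack the terminal carbon C3, and the allyl cation C4–C5–C6 is captured at C6 by the carboxylate on the tether face. This gives (3S,3aR,4R,6S,7Z,7aS)-3-acetoxy-4-[(tert-butyldimethylsilyl)oxy]-6-ethenyl-7-(1-iodopropan-2-ylidene)-3,6-dimethylhexahydro-1-benzofuran-2(3H)-one F3. F3 is reduced under the conditions of step 13 and the route is rejoined at 20.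

Step 13. The hydride may go to the primary allyl terminus C3 (giving the isopropylidene isomer), or zerovalent palladium may ionize the allylic lactone C6–O bond. The fallback is an allylic diazene rearrangement and sets out from 19. N-Isopropylidene-N'-2-nitrobenzenesulfonylhydrazine with K2CO3 and NaI (cat.) in DMF should displace the primary chloride to give (3S,3aR,4R,6S,7Z,7aS)-3-acetoxy-4-[(tert-butyldimethylsilyl)oxy]-6-ethenyl-3,6-dimethyl-7-{1-[1-(2-nitrobenzenesulfonyl)-2-(propan-2-ylidene)hydrazinyl]propan-2-ylidene}hexahydro-1-benzofuran-2(3H)-one F4. Hydrolysis in CF3CH2OH–H2O with AcOH at 23 °C removes acetone and the sulfinic acid and releases (3S,3aR,4R,6S,7Z,7aS)-3-acetoxy-4-[(tert-butyldimethylsilyl)oxy]-7-(1-diazenylpropan-2-ylidene)-6-ethenyl-3,6-dimethylhexahydro-1-benzofuran-2(3H)-one F5. F5 loses dinitrogen by a retro-ene shift that can only deliver hydrogen to C5, on the open top face, and the route is rejoined at 20.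

**Further compounds**
F1 | step 8 | (2S,5S)-5-bromo-2-tert-butyl-5-methyl-1,3-dioxolan-4-one | C[C@@]1(Br)O[C@@H](C(C)(C)C)OC1=O
F2 | step 8 | (2R,5S)-2-tert-butyl-5-[(1R,2R,4S)-2-[(tert-butyldimethylsilyl)oxy]-4-ethenyl-4-methyl-5-oxocyclohexyl]-5-methyl-1,3-dioxolan-4-one | C=C[C@]1(C)C[C@@H](O[Si](C)(C)C(C)(C)C)[C@H]([C@]2(C)O[C@@H](C(C)(C)C)OC2=O)CC1=O
F3 | step 12 | (3S,3aR,4R,6S,7Z,7aS)-3-acetoxy-4-[(tert-butyldimethylsilyl)oxy]-6-ethenyl-7-(1-iodopropan-2-ylidene)-3,6-dimethylhexahydro-1-benzofuran-2(3H)-one | C=C[C@]1(C)C[C@@H](O[Si](C)(C)C(C)(C)C)[C@H]2[C@H](OC(=O)[C@@]2(C)OC(C)=O)/C1=C(/C)CI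
F4 | step 13 | (3S,3aR,4R,6S,7Z,7aS)-3-acetoxy-4-[(tert-butyldimethylsilyl)oxy]-6-ethenyl-3,6-dimethyl-7-{1-[1-(2-nitrobenzenesulfonyl)-2-(propan-2-ylidene)hydrazinyl]propan-2-ylidene}hexahydro-1-benzofuran-2(3H)-one | C=C[C@]1(C)C[C@@H](O[Si](C)(C)C(C)(C)C)[C@H]2[C@H](OC(=O)[C@@]2(C)OC(C)=O)/C1=C(/C)CN(N=C(C)C)S(=O)(=O)c1ccccc1[N+](=O)[O-]
F5 | step 13 | (3S,3aR,4R,6S,7Z,7aS)-3-acetoxy-4-[(tert-butyldimethylsilyl)oxy]-7-(1-diazenylpropan-2-ylidene)-6-ethenyl-3,6-dimethylhexahydro-1-benzofuran-2(3H)-one | C=C[C@]1(C)C[C@@H](O[Si](C)(C)C(C)(C)C)[C@H]2[C@H](OC(=O)[C@@]2(C)OC(C)=O)/C1=C(/C)CN=N
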